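**Retrosynthetic overview**

1. Target 27 ⇐ 26 (silyl ether removal) ⇐ bromo vinyl-oxirane 23 + CO2. The C11–C12 bond comes from carboxylation of the C11 alkenylmagnesium; the O–C6 bond comes from palladium-catalysed 1,4-opening of the C3–C4 oxirane / C5=C6 olefin by that carboxylate.
2. Enabling feature: C6 is allylic to the ring olefin C4=C5 and 1,4 to the C3 carbinol (the cis-2-ene-1,4-dioxy unit C3(OH)–C4(Me)=C5–C6(O) of the ten-membered ring), and C6 is γ to C12 through C7–C11. A trans-C3/C4 oxirane beside a Z-C5=C6 olefin is therefore a latent allyl cation that a C11 carboxylate closes 5-exo, with 1,4-chirality transfer from C4 to C6.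
3. Ten-membered carbocycle 21 ⇐ ring-closing metathesis at C5=C6 of triene 20; C7 and C8 ⇐ Evans syn-aldol of 3-bromobut-3-enoyl imide 14 with aldehyde 10.
4. Aldehyde 10 ⇐ geraniol 1: Sharpless epoxidation and reductive opening (C10), SeO2 oxidation, second Sharpless epoxidation (C3, C4), methylenation.
5. Ring order: oxirane (step 5), ten-membered carbocycle (step 15), γ-lactone (step 18).

Key step: step 18

Remark: locants are read off the target (ring C1–C10, lactone carbons C11–C13; C6 bears the lactone oxygen, C7 the lactone branch, C8 the tiglate, C10 the tertiary and C3 the secondary hydroxyl); 3-bromobut-3-enoic acid and tigloyl chloride are taken as purchasable.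

**Route**

Step 1
Reactants: 1 geraniol
Product: 2 (2S,3S)-2,3-epoxygeraniol
Conditions: Ti(OiPr)4 (cat.), L-(+)-diethyl tartrate (cat.), t-BuOOH, 4 Å MS, CH2Cl2, −20 °C
Reagents that add atoms: tert-butyl hydroperoxide CC(C)(C)OO
Why: Sharpless asymmetric epoxidation of the allylic alcohol with the L-(+)-tartrate catalyst delivers oxygen to one olefin face and so sets the future C10 configuration, while the remote trisubstituted olefin is not an allylic alcohol and stays untouched.

Step 2
Reactants: 2 (2S,3S)-2,3-epoxygeraniol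
Product: 3 (3S)-3,7-dimethyloct-6-ene-1,3-diol
Conditions: NaAlH2(OCH2CH2OMe)2, THF, 0 °C → rt
Reagents that add atoms: none
Why: Regioselective reductive opening of a 2,3-epoxy alcohol: the alkoxy-aluminate delivers hydride intramolecularly to the carbon next to the carbinol (future C9), so the tertiary C–O bond and the C10 configuration are kept and the 1,3-diol results.

Step 3
Reactants: 3 (3S)-3,7-dimethyloct-6-ene-1,3-diol
Product: 5 (3S)-3-(tert-butyldimethylsilyloxy)-3,7-dimethyl-1-(triethylsilyloxy)oct-6-ene, via primary triethylsilyl ether 4 (not isolated)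
Conditions: TESCl (1.05 equiv), imidazole, CH2Cl2, 0 °C; then TBSOTf, 2,6-lutidine, 0 °C → rt
Reagents that add atoms: chlorotriethylsilane CC[Si](Cl)(CC)CC; tert-butyldimethylsilyl trifluoromethanesulfonate CC(C)(C)[Si](C)(C)OS(=O)(=O)C(F)(F)F
Why: Chemoselective silylation in one flask: the primary hydroxyl reacts with the silyl chloride, the hindered tertiary hydroxyl only with the silyl triflate, and no stereocentre is touched.

Step 4
Reactants: 5 bis-silyl ether
Product: 6 (2E,6S)-6-(tert-butyldimethylsilyloxy)-2,6-dimethyl-8-(triethylsilyloxy)oct-2-en-1-ol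
Conditions: SeO2 (cat.), t-BuOOH, CH2Cl2, 0 °C → rt
Reagents that add atoms: tert-butyl hydroperoxide CC(C)(C)OO
Why: SeO2-catalysed allylic oxidation (ene reaction followed by [2,3]-sigmatropic shift) of a gem-dimethyl olefin is selective for the (E)-methyl group and should give the (E)-2-methyl allylic alcohol (future C5).

Step 5
Reactants: 6 (E)-allylic alcohol
Product: 7 (2S,3S)-epoxy alcohol
Conditions: Ti(OiPr)4 (cat.), L-(+)-diethyl tartrate (cat.), t-BuOOH, 4 Å MS, CH2Cl2, −20 °C
Reagents that add atoms: tert-butyl hydroperoxide CC(C)(C)OO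
Why: A second Sharpless asymmetric epoxidation with the same L-(+)-tartrate is reagent-controlled and sets C3 and C4 as the (S,S)-trans-oxirane, independent of the remote C10 centre.

Step 6
Reactants: 7 epoxy alcohol
Product: 8 (2R,3S)-epoxy aldehyde
Conditions: Dess–Martin periodinane, pyridine, CH2Cl2, 0 °C → rt
Reagents that add atoms: none
Why: Dess–Martin oxidation buffered with pyridine converts the primary alcohol into the aldehyde without opening the oxirane, and the fully substituted α-carbon C4 cannot epimerise.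

Step 7
Reactants: 8 epoxy aldehyde
Product: 9 (2S,3S)-2-ethenyl-2-methyloxirane
Conditions: Ph3PCH3Br, KN(SiMe3)2, THF, 0 °C; then 8, −78 → 0 °C
Reagents that add atoms: methyltriphenylphosphonium bromide C[P+](c1ccccc1)(c1ccccc1)c1ccccc1.[Br-]
Why: Wittig methylenation of the non-enolisable aldehyde gives the vinyl oxirane, which carries the future allyl unit C4–C5, with no change at any stereocentre.

Step 8
Reactants: 9 vinyl oxirane
Product: 10 (3S)-aldehyde (C8 aldehyde)
Conditions: (COCl)2, DMSO, CH2Cl2, −78 → −30 °C; Et3N, → 0 °C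
Reagents that add atoms: none
Why: Under Swern conditions a primary triethylsilyl ether is oxidised directly to the aldehyde because the chlorosulfonium salt attacks the silyl ether oxygen, while the tertiary TBS ether and the oxirane are inert.

Step 9
Reactants: 11 3-bromobut-3-enoic acid; 12 (4S)-4-benzyl-1,3-oxazolidin-2-one
Product: 14 (4S)-4-benzyl-3-(3-bromobut-3-enoyl)-1,3-oxazolidin-2-one, via mixed pivalic anhydride 13 (not isolated)
Conditions: PivCl, Et3N, THF, −20 °C; then LiCl, 12, −20 °C → rt
Reagents that add atoms: pivaloyl chloride CC(C)(C)C(=O)Cl (its atoms stay in intermediate 13 only)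
Why: N-Acylation of the Evans oxazolidinone through the mixed anhydride with LiCl and Et3N is a mild standard method that needs no strong base and so should avoid dehydrobromination of the β,γ-unsaturated acid.

Step 10
Reactants: 14 bromobutenoyl imide; 10 aldehyde
Product: 16 (2S,3R,5S)-syn-aldol imide, via dibutylboron Z-enolate 15 (not isolated)
Conditions: Bu2BOTf, i-Pr2NEt, CH2Cl2, −78 → 0 °C; then 10, −78 → 0 °C; pH 7 buffer, MeOH, H2O2, 0 °C
Reagents that add atoms: dibutylboron trifluoromethanesulfonate CCCCB(CCCC)OS(=O)(=O)C(F)(F)F (its atoms stay in intermediate 15 only)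
Why: Evans syn-aldol reaction: the (Z)-boron enolate reacts through a Zimmerman–Traxler chair in which the (S)-benzyl auxiliary shields one enolate face, so C7 and C8 are set 2,3-syn under reagent control whatever the remote centres.

Step 11
Reactants: 16 aldol imide
Product: 17 C8 triethylsilyl ether
Conditions: TESOTf, 2,6-lutidine, CH2Cl2, −78 °C
Reagents that add atoms: triethylsilyl trifluoromethanesulfonate CC[Si](CC)(CC)OS(=O)(=O)C(F)(F)F
Why: Silylation of the secondary aldol hydroxyl with the silyl triflate and a hindered base at low temperature blocks retro-aldol and β-elimination in the next steps and leaves the oxirane intact.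

Step 12
Reactants: 17 silylated imide
Product: 18 (2R,3R,5S)-primary alcohol
Conditions: LiBH4, H2O (1 equiv), Et2O, 0 °C
Reagents that add atoms: none
Why: Reductive removal of the Evans auxiliary: LiBH4 reduces the activated imide carbonyl (C6) to the primary alcohol without touching the oxirane, the alkenyl bromide or the silyl ethers, and the auxiliary is recovered.

Step 13
Reactants: 18 primary alcohol
Product: 19 (2S,3R,5S)-aldehyde
Conditions: Dess–Martin periodinane, pyridine, CH2Cl2, 0 °C
Reagents that add atoms: none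
Why: Buffered Dess–Martin oxidation gives the α-branched aldehyde under non-basic conditions, and the crude aldehyde is used at once so that C7 is not epimerised.

Step 14
Reactants: 19 aldehyde
Product: 20 (3R,4R,6S)-triene
Conditions: Ph3PCH3Br, KN(SiMe3)2, THF, 0 °C; then 19, −78 → 0 °C
Reagents that add atoms: methyltriphenylphosphonium bromide C[P+](c1ccccc1)(c1ccccc1)c1ccccc1.[Br-]
Why: Wittig methylenation at low temperature should add to the aldehyde faster than the ylide deprotonates C7, turning C6 into the vinyl group needed for ring closure with C7 unchanged.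

Step 15
Reactants: 20 triene
Product: 21 ten-membered (Z)-olefin with trans-oxirane
Conditions: second-generation Grubbs catalyst RuCl2(=CHPh)(PCy3)(H2IMes) (10 mol%), CH2Cl2 (1 mM), 40 °C
Reagents that add atoms: none
Why: Ring-closing olefin metathesis joins the two monosubstituted vinyl groups (the 1,1-disubstituted bromoalkene is a spectator) into the ten-membered carbocycle, and because the ring already holds the trans-oxirane the cis (Z) C5=C6 olefin is the less strained product of this reversible reaction.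

Step 16
Reactants: 21 macrocyclic bis-silyl ether
Product: 22 C8 alcohol
Conditions: Bu4NF (1.1 equiv), AcOH (1.1 equiv), THF, 0 °C
Reagents that add atoms: none
Why: Buffered fluoride desilylation cleaves the secondary triethylsilyl ether much faster than the hindered tertiary TBS ether and is mild enough for the vinyl oxirane.

Step 17
Reactants: 22 C8 alcohol
Product: 23 C8 tiglate
Conditions: tigloyl chloride, pyridine, DMAP (cat.), CH2Cl2, 0 °C → rt
Reagents that add atoms: (E)-2-methylbut-2-enoyl chloride C/C=C(\C)C(=O)Cl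
Why: DMAP-catalysed acylation of the only free hydroxyl installs the ester, and its E geometry is that of the acid chloride.

Step 18
Reactants: 23 bromo vinyl-oxirane tiglate
Product: 26 C10-O-TBS α-methylene lactone, via alkenylmagnesium species 24 (not isolated), via lithium carboxylate 25 (not isolated)
Conditions: i-Pr(n-Bu)2MgLi (from i-PrMgCl + 2 n-BuLi), THF, −78 °C; CO2 (1 atm), −78 → 0 °C; Ar purge; Pd(PPh3)4 (5 mol%), 0 °C → rt; aq. NH4Cl
Reagents that add atoms: carbon dioxide O=C=O; lithium dibutyl(isopropyl)magnesate CCCC[Mg]CCCC.[Li]C(C)C (its atoms stay in intermediate 24 only)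
Why: Bromine–magnesium exchange with the magnesate at −78 °C, which should be faster than attack on the ester or the oxirane, gives alkenylmagnesium 24, and CO2 insertion forms the C11–C12 bond in acrylate 25; zerovalent palladium then ionises the vinyl oxirane anti to the C4–O bond to a π-allylpalladium alkoxide over C4–C6, and the tethered carboxylate attacks C6 anti to palladium to form the O–C6 bond. The closest known reaction types are the carboxylation of alkenylmagnesium reagents made by halogen–magnesium exchange and the palladium-catalysed 1,4-addition of carboxylates to vinyl epoxides (Tsuji–Trost allylic substitution). The γ-lactone (O–C6–C7–C11–C12) closes in the 5-exo mode on the allyl terminus C6, whereas attack at the tertiary terminus C4 would need a seven-membered ring. The new stereocentre C6 is controlled by double inversion: the oxygen nucleophile enters on the face the oxirane oxygen left, so the C4 configuration from step 5 is transferred to C6 (R), the lactone is cis-fused to the C7 centre from step 10, and the C3 carbinol is set free with its configuration unchanged. The step needs Z geometry of the new C4=C5 olefin and ring closure before π–σ–π equilibration; the Z-C5=C6 olefin holds C7 in the anti position of the allyl unit, the C4 methyl group would clash with C7 if it were anti too, so ring carbon C3 takes the anti position (the U-shaped cis,cis arrangement a ten-membered ring accommodates), and the carboxylate sits directly on C7, which should make closure faster than isomerisation.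

Step 19
Reactants: 26 C10-O-TBS lactone
Product: 27 target CNP0137971.1
Conditions: HF·pyridine, pyridine, THF, 0 °C → rt
Reagents that add atoms: none
Why: Fluoride-driven desilylation (Si–F bond formation) with buffered HF·pyridine cleaves the tertiary silyl ether under conditions that the α-methylene lactone, the allylic alcohol and the tiglate should tolerate.

**Compound list**

1 | geraniol, (2E)-3,7-dimethylocta-2,6-dien-1-ol | CC(C)=CCC/C(C)=C/CO | starting material
2 | [(2S,3S)-3-methyl-3-(4-methylpent-3-en-1-yl)oxiran-2-yl]methanol | CC(C)=CCC[C@]1(C)O[C@H]1CO | intermediate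
3 | (3S)-3,7-dimethyloct-6-ene-1,3-diol | CC(C)=CCC[C@](C)(O)CCO | intermediate
4 | (3S)-3,7-dimethyl-1-(triethylsilyloxy)oct-6-en-3-ol | CC(C)=CCC[C@](C)(O)CCO[Si](CC)(CC)CC | intermediate
5 | (3S)-3-(tert-butyldimethylsilyloxy)-3,7-dimethyl-1-(triethylsilyloxy)oct-6-ene | CC(C)=CCC[C@](C)(O[Si](C)(C)C(C)(C)C)CCO[Si](CC)(CC)CC | intermediate
6 | (2E,6S)-6-(tert-butyldimethylsilyloxy)-2,6-dimethyl-8-(triethylsilyloxy)oct-2-en-1-ol | OC/C(C)=C/CC[C@](C)(O[Si](C)(C)C(C)(C)C)CCO[Si](CC)(CC)CC | intermediate
7 | [(2S,3S)-3-[(3S)-3-(tert-butyldimethylsilyloxy)-3-methyl-5-(triethylsilyloxy)pentyl]-2-methyloxiran-2-yl]methanol | OC[C@]1(C)O[C@H]1CC[C@](C)(O[Si](C)(C)C(C)(C)C)CCO[Si](CC)(CC)CC | intermediate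
8 | (2R,3S)-3-[(3S)-3-(tert-butyldimethylsilyloxy)-3-methyl-5-(triethylsilyloxy)pentyl]-2-methyloxirane-2-carbaldehyde | O=C[C@]1(C)O[C@H]1CC[C@](C)(O[Si](C)(C)C(C)(C)C)CCO[Si](CC)(CC)CC | intermediate
9 | (2S,3S)-3-[(3S)-3-(tert-butyldimethylsilyloxy)-3-methyl-5-(triethylsilyloxy)pentyl]-2-ethenyl-2-methyloxirane | C=C[C@]1(C)O[C@H]1CC[C@](C)(O[Si](C)(C)C(C)(C)C)CCO[Si](CC)(CC)CC | intermediate
10 | (3S)-3-(tert-butyldimethylsilyloxy)-5-[(2S,3S)-3-ethenyl-3-methyloxiran-2-yl]-3-methylpentanal | C=C[C@]1(C)O[C@H]1CC[C@](C)(O[Si](C)(C)C(C)(C)C)CC=O | intermediate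
11 | 3-bromobut-3-enoic acid | C=C(Br)CC(=O)O | starting material
12 | (4S)-4-benzyl-1,3-oxazolidin-2-one | O=C1N[C@@H](Cc2ccccc2)CO1 | starting material
13 | 3-bromobut-3-enoic pivalic anhydride | C=C(Br)CC(=O)OC(=O)C(C)(C)C | intermediate
14 | (4S)-4-benzyl-3-(3-bromobut-3-enoyl)-1,3-oxazolidin-2-one | C=C(Br)CC(=O)N1[C@@H](Cc2ccccc2)COC1=O | intermediate
15 | dibutylboron (Z)-enolate of 14 | C=C(Br)/C=C(\OB(CCCC)CCCC)N1[C@@H](Cc2ccccc2)COC1=O | intermediate
16 | (4S)-4-benzyl-3-[(2S,3R,5S)-2-(1-bromoethenyl)-5-(tert-butyldimethylsilyloxy)-7-[(2S,3S)-3-ethenyl-3-methyloxiran-2-yl]-3-hydroxy-5-methylheptanoyl]-1,3-oxazolidin-2-one | C=C[C@]1(C)O[C@H]1CC[C@](C)(O[Si](C)(C)C(C)(C)C)C[C@@H](O)[C@H](C(Br)=C)C(=O)N2[C@@H](Cc3ccccc3)COC2=O | intermediate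
17 | (4S)-4-benzyl-3-[(2S,3R,5S)-2-(1-bromoethenyl)-5-(tert-butyldimethylsilyloxy)-7-[(2S,3S)-3-ethenyl-3-methyloxiran-2-yl]-5-methyl-3-(triethylsilyloxy)heptanoyl]-1,3-oxazolidin-2-one | C=C[C@]1(C)O[C@H]1CC[C@](C)(O[Si](C)(C)C(C)(C)C)C[C@@H](O[Si](CC)(CC)CC)[C@H](C(Br)=C)C(=O)N2[C@@H](Cc3ccccc3)COC2=O | intermediate
18 | (2R,3R,5S)-2-(1-bromoethenyl)-5-(tert-butyldimethylsilyloxy)-7-[(2S,3S)-3-ethenyl-3-methyloxiran-2-yl]-5-methyl-3-(triethylsilyloxy)heptan-1-ol | C=C[C@]1(C)O[C@H]1CC[C@](C)(O[Si](C)(C)C(C)(C)C)C[C@@H](O[Si](CC)(CC)CC)[C@H](C(Br)=C)CO | intermediate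
19 | (2S,3R,5S)-2-(1-bromoethenyl)-5-(tert-butyldimethylsilyloxy)-7-[(2S,3S)-3-ethenyl-3-methyloxiran-2-yl]-5-methyl-3-(triethylsilyloxy)heptanal | C=C[C@]1(C)O[C@H]1CC[C@](C)(O[Si](C)(C)C(C)(C)C)C[C@@H](O[Si](CC)(CC)CC)[C@H](C(Br)=C)C=O | intermediate
20 | (3R,4R,6S)-3-(1-bromoethenyl)-6-(tert-butyldimethylsilyloxy)-8-[(2S,3S)-3-ethenyl-3-methyloxiran-2-yl]-6-methyl-4-(triethylsilyloxy)oct-1-ene | C=C[C@]1(C)O[C@H]1CC[C@](C)(O[Si](C)(C)C(C)(C)C)C[C@@H](O[Si](CC)(CC)CC)[C@H](C(Br)=C)C=C | intermediate
21 | (1S,2Z,4R,5R,7S,10S)-4-(1-bromoethenyl)-7-(tert-butyldimethylsilyloxy)-1,7-dimethyl-5-(triethylsilyloxy)-11-oxabicyclo[8.1.0]undec-2-ene | C=C(Br)[C@@H]1/C=C\[C@]2(C)O[C@H]2CC[C@](C)(O[Si](C)(C)C(C)(C)C)C[C@H]1O[Si](CC)(CC)CC | intermediate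
22 | (1S,2Z,4R,5R,7S,10S)-4-(1-bromoethenyl)-7-(tert-butyldimethylsilyloxy)-1,7-dimethyl-11-oxabicyclo[8.1.0]undec-2-en-5-ol | C=C(Br)[C@@H]1/C=C\[C@]2(C)O[C@H]2CC[C@](C)(O[Si](C)(C)C(C)(C)C)C[C@H]1O | intermediate
23 | (1S,2Z,4R,5R,7S,10S)-4-(1-bromoethenyl)-7-(tert-butyldimethylsilyloxy)-1,7-dimethyl-11-oxabicyclo[8.1.0]undec-2-en-5-yl (2E)-2-methylbut-2-enoate | C=C(Br)[C@@H]1/C=C\[C@]2(C)O[C@H]2CC[C@](C)(O[Si](C)(C)C(C)(C)C)C[C@H]1OC(=O)/C(C)=C/C | intermediate
24 | alkenylmagnesium species from 23 (magnesium in place of bromine at C11; drawn as the butylmagnesium form of the lithium magnesate) | C=C([Mg]CCCC)[C@@H]1/C=C\[C@]2(C)O[C@H]2CC[C@](C)(O[Si](C)(C)C(C)(C)C)C[C@H]1OC(=O)/C(C)=C/C | intermediate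
25 | C11 carboxylate of the vinyl oxirane (2-substituted acrylate, drawn as the lithium salt) | C=C(C(=O)[O-])[C@@H]1/C=C\[C@]2(C)O[C@H]2CC[C@](C)(O[Si](C)(C)C(C)(C)C)C[C@H]1OC(=O)/C(C)=C/C.[Li+] | intermediate
26 | (3aS,4R,6S,9S,10Z,11aR)-6-(tert-butyldimethylsilyloxy)-9-hydroxy-6,10-dimethyl-3-methylidene-2-oxo-2,3,3a,4,5,6,7,8,9,11a-decahydrocyclodeca[b]furan-4-yl (2E)-2-methylbut-2-enoate | C=C1C(=O)O[C@@H]2/C=C(/C)[C@@H](O)CC[C@](C)(O[Si](C)(C)C(C)(C)C)C[C@@H](OC(=O)/C(C)=C/C)[C@H]12 | intermediate
27 | CNP0137971.1, (3aS,4R,6S,9S,10Z,11aR)-6,9-dihydroxy-6,10-dimethyl-3-methylidene-2-oxo-2,3,3a,4,5,6,7,8,9,11a-decahydrocyclodeca[b]furan-4-yl (2E)-2-methylbut-2-enoate | C=C1C(=O)O[C@@H]2/C=C(/C)[C@@H](O)CC[C@](C)(O)C[C@@H](OC(=O)/C(C)=C/C)[C@H]12 | target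

**Totals**

Total step count: 19. Longest linear sequence: 18 steps (steps 1–8 and 10–19, from geraniol).

**Steps most likely to fail**

Step 18. The alkenylmagnesium may attack the neighbouring tiglate carbonyl before CO2 is taken up, halide or Lewis-acidic magnesium may open the vinyl oxirane before palladium acts, or the π-allyl unit may undergo syn–anti equilibration with loss of the Z geometry and of the C6 configuration. The fallback sets out from 23 and comes back at 26; it brings in the C6 oxygen and the C12 carbon separately, without any organomagnesium species and with carbon monoxide as the one-carbon source. Pd(PPh3)4-catalysed 1,4-addition of acetic acid to the vinyl oxirane of 23 (THF, 0 °C) should give the C3-hydroxy C6-acetate, hydroxy acetate F1. Methanolysis of the allylic acetate (K2CO3, MeOH, 0 °C; the hindered conjugated tiglate reacts far more slowly) gives the cis-ene-diol F2. Pd(PPh3)4-catalysed cyclocarbonylation of the 2-bromo homoallylic alcohol in F2 (CO 1 atm, Et3N, THF, 50 °C) closes the α-methylene lactone to 26.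

Step 15. Intermolecular metathesis may lead to oligomers instead of ring closure, initiation at the vinyl group on the fully substituted oxirane carbon may be slow, or the E olefin may form. The fallback sets out from 18 and comes back at 21; it closes the ring by an intramolecular Wittig reaction of a non-stabilised ylide, which is Z-selective by itself. Alcohol 18 is converted into the primary iodide F3 (I2, PPh3, imidazole, CH2Cl2). The vinyl group on the oxirane is cleaved to the epoxy aldehyde F4 (OsO4 cat., N-methylmorpholine N-oxide, then NaIO4; the electron-poor bromoalkene reacts more slowly). PPh3 in MeCN at 60 °C gives the phosphonium iodide F5. Slow addition of F5 to KN(SiMe3)2 in THF at high dilution closes the Z-C5=C6 olefin to 21.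

Step 14. The basic ylide may deprotonate the α-branched, doubly activated aldehyde, causing epimerisation at C7 or β-elimination of the triethylsilyloxy group. The fallback sets out from 19 and comes back at 20; it is a Peterson olefination in two stages. Addition of the weakly basic organocerium reagent made from Me3SiCH2MgCl and CeCl3 to 19 (THF, −78 °C) gives the β-hydroxysilane F6 as a mixture at the new carbinol carbon, which is of no consequence. KH in THF (0 °C) then effects syn-elimination to 20.

Further compounds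
F1 | step 18 | C6 acetate of the (3S,6R)-cyclodec-4(Z)-ene-3,6-diol bearing 7-(1-bromoethenyl), 8-tigloyloxy and 10-OTBS groups (target locants) | C=C(Br)[C@@H]1[C@H](OC(C)=O)/C=C(/C)[C@@H](O)CC[C@](C)(O[Si](C)(C)C(C)(C)C)C[C@H]1OC(=O)/C(C)=C/C
F2 | step 18 | (3S,6R)-cyclodec-4(Z)-ene-3,6-diol bearing 7-(1-bromoethenyl), 8-tigloyloxy and 10-OTBS groups (target locants) | C=C(Br)[C@@H]1[C@H](O)/C=C(/C)[C@@H](O)CC[C@](C)(O[Si](C)(C)C(C)(C)C)C[C@H]1OC(=O)/C(C)=C/C
F3 | step 15 | primary iodide from 18 (iodine in place of the C6 hydroxyl) | C=C[C@]1(C)O[C@H]1CC[C@](C)(O[Si](C)(C)C(C)(C)C)C[C@@H](O[Si](CC)(CC)CC)[C@H](C(Br)=C)CI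
F4 | step 15 | iodo epoxy aldehyde (C5 aldehyde on the oxirane, C6 iodide) | O=C[C@]1(C)O[C@H]1CC[C@](C)(O[Si](C)(C)C(C)(C)C)C[C@@H](O[Si](CC)(CC)CC)[C@H](C(Br)=C)CI
F5 | step 15 | C6 triphenylphosphonium iodide of the epoxy aldehyde | O=C[C@]1(C)O[C@H]1CC[C@](C)(O[Si](C)(C)C(C)(C)C)C[C@@H](O[Si](CC)(CC)CC)[C@H](C(Br)=C)C[P+](c2ccccc2)(c2ccccc2)c2ccccc2.[I-]
F6 | step 14 | β-hydroxysilane from 19 (C6 carbinol bearing CH2SiMe3, mixture at C6) | C=C[C@]1(C)O[C@H]1CC[C@](C)(O[Si](C)(C)C(C)(C)C)C[C@@H](O[Si](CC)(CC)CC)[C@H](C(Br)=C)C(O)C[Si](C)(C)C
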